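C1 is the =CH2-bearing ring carbon, C2 and C3 are CH2, C4 bears the oxolane, C5 bears OH, and C6/C7 are the fusion carbons. C8 (CH2), C9 and C10 (C–CH3) complete the cyclopentene, and C1' (quaternary) to C4' belong to the oxolane.
Enabling feature: in the seven-membered ring the carbinol C5 and the latent ketone C1 flank the fusion carbons C6/C7, and the oxolanyl carbon C4 adjoins C5. C2–C1–C7–C6–C5 with an oxygen bridging C2 and C5 is therefore the five-carbon unit of a 3-oxidopyrylium, and C3–C4 is the vinyl group of cis-furanoid linalool oxide.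
Retrosynthetic cuts: C1=CH2 (methylenation), C9=C10 (metathesis), C7–C8 (allylation), C6–C10 (conjugate addition), C2–O (reductive bridge opening), then C2–C3 and C4–C5 together ([5+2]).
Forward ring order: oxolane from linalool, pyranone from furfuryl alcohol, oxygen-bridged seven-membered carbocycle in the cycloaddition, bridge opening, cyclopentene last.
Stereochemistry: C1' comes from (R)-linalool and C4' from reagent-controlled epoxidation followed by invertive 5-exo opening. C4/C5 come from the exo topology and vinyl-face selection of the cycloaddition, C6 from addition anti to the C5 oxygen, and C7 from allylation anti to the C6 substituent (trans fusion).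
Key step: step 6

Conventions: Ox = (2R,5S)-5-(2-acetoxypropan-2-yl)-2-methyloxolan-2-yl, with the bond from C1' to C4 and the CMe2OAc group cis on the oxolane. β is the ring face that carries the C5 oxygen and α is the opposite face.
Assumption: commercial (R)-(−)-linalool is highly but not perfectly enantioenriched. Because C4' is set under reagent control, most of the (S)-antipode should end up in the trans-configured oxide, which is removed with the pyranoid isomer at compound 3.

Step 1
Reactants: 1 (R)-(−)-linalool
Product: 2 (3R,6R)-6,7-epoxylinalool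
Conditions: D-fructose-derived Shi ketone (1,2:4,5-di-O-isopropylidene-β-D-erythro-hexo-2,3-diulo-2,6-pyranose, 0.3 equiv), KHSO5 (as Oxone, 2KHSO5·KHSO4·K2SO4), K2CO3, Bu4NHSO4 (cat.), Na2B4O7/Na2EDTA buffer, MeCN–CH2(OMe)2–H2O, 0 °C
Reagents that add atoms: potassium peroxymonosulfate KHSO5, [K+].[O-]S(=O)(=O)OO
Why: Shi asymmetric epoxidation, in which the chiral dioxirane attacks only the electron-rich trisubstituted C6=C7 alkene (the vinyl group is too electron-poor) through the spiro transition state that should give the (6R)-epoxide under reagent control, independent of C3.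

Step 2
Reactants: 2 (3R,6R)-6,7-epoxylinalool
Product: 3 (2S,5R)-cis-furanoid linalool oxide (vinyl and 2-hydroxypropan-2-yl cis)
Conditions: camphorsulfonic acid (0.1 equiv), CH2Cl2, 0 °C
Reagents that add atoms: none
Why: Acid-catalysed intramolecular epoxide opening (5-exo-tet, SN2-like), in which the tertiary hydroxyl attacks the secondary epoxide carbon with inversion so that (6R) becomes the (2S) oxolane carbon cis to the vinyl group, the C3–O bond stays intact, and the minor 6-endo pyranoid isomer is removed by chromatography.

Step 3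
Reactants: 3 (2S,5R)-cis-furanoid linalool oxide
Product: 4 cis-linalool oxide acetate, 2-[(2S,5R)-5-ethenyl-5-methyloxolan-2-yl]propan-2-yl acetate
Conditions: Ac2O, Et3N, DMAP (0.2 equiv), CH2Cl2, 40 °C
Reagents that add atoms: acetic anhydride, CC(=O)OC(C)=O
Why: DMAP-catalysed acylation through the N-acetylpyridinium ion is the standard way to esterify a tertiary alcohol, it touches no stereocentre, and it installs the final ester of the target at the outset.

Step 4
Reactants: 5 furfuryl alcohol
Product: 6 6-hydroxy-2H-pyran-3(6H)-one (racemic)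
Conditions: mCPBA, CH2Cl2, 0 °C to rt
Reagents that add atoms: mCPBA, O=C(OO)c1cccc(Cl)c1
Why: Achmatowicz rearrangement, in which peracid oxidation of the furan and ring closure by the side-chain hydroxyl give the six-membered lactol enone, whose racemic anomeric centre is of no consequence.

Step 5
Reactants: 6 6-hydroxy-2H-pyran-3(6H)-one
Product: 7 6-acetoxy-2H-pyran-3(6H)-one (racemic)
Conditions: Ac2O, pyridine, DMAP (cat.), CH2Cl2, 0 °C
Reagents that add atoms: acetic anhydride, CC(=O)OC(C)=O
Why: O-acetylation of the lactol provides the leaving group for ylide generation, and its stereocentre is erased in the next step.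

Step 6
Reactants: 4 cis-linalool oxide acetate; 7 6-acetoxy-2H-pyran-3(6H)-one
Product: 9 (1S,5S,6R)-6-exo-Ox-8-oxabicyclo[3.2.1]oct-3-en-2-one, via 3-oxidopyrylium ylide 8 (not isolated)
Conditions: Et3N (1.5 equiv), 4 (10 equiv, excess recovered), minimum MeCN, 80 °C, 7 added slowly by syringe pump
Reagents that add atoms: none
Why: Et3N enolises 7 and expels its acetate to give the planar 3-oxidopyrylium 8, whose two carbons flanking the ring oxygen add suprafacially and in concert across the vinyl group of 4, so that C2–C3 and C4–C5 form together. The closest known reaction type is the intermolecular oxidopyrylium–alkene [5+2] cycloaddition of Achmatowicz-derived acetoxypyranones with monosubstituted alkenes, of which a vinyl group on a fully substituted carbon is a demanding member. The seven-membered carbocycle, and with it the five-membered ether ring of the bicycle, closes in a bridged [π4s+π2s] cycloaddition mode rather than by a chain cyclisation. The step needs 6-regiochemistry, which follows from the larger frontier coefficients at the ylide carbon next to the oxido carbon pairing with the terminal CH2 (C3), so that C4 ends next to the bridgehead C5. C2 and C5 are tied cis by the oxygen bridge, C4 is set relative to C5 by the exo transition state in which the bulky quaternary C1' avoids the three-carbon enone bridge and ends syn to the bridging oxygen, and the absolute sense comes from the vinyl face exposed in the staggered conformer with the oxolane oxygen inside, the ring CH2 anti and the methyl outside, which leads to (4R). Face selection is the weakest of these controls, so the diastereomeric exo adduct is expected as a by-product to be removed by chromatography, while slow addition of 7 to a large recoverable excess of 4 keeps the ylide dilute and holds back its second-order dimerisation.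

Step 7
Reactants: 9 6-exo-Ox-8-oxabicyclo[3.2.1]oct-3-en-2-one
Product: 10 4-exo-phenylthio-6-exo-Ox-8-oxabicyclo[3.2.1]octan-2-one (SPh on C6, β)
Conditions: PhSH (1.1 equiv), Et3N (0.1 equiv), CH2Cl2, 0 °C
Reagents that add atoms: thiophenol, Sc1ccccc1
Why: Base-catalysed thia-Michael addition from the open exo face masks the enone, whose C5–O bond would otherwise be vinylogously activated towards reduction, keeps the position of the later C6=C7 bond marked, and creates only a temporary centre at C6.

Step 8
Reactants: 10 4-exo-phenylthio-6-exo-Ox-8-oxabicyclo[3.2.1]octan-2-one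
Product: 11 4β-Ox-5β-hydroxy-6β-phenylthiocycloheptan-1-one
Conditions: SmI2 (2.5 equiv), MeOH (5 equiv), THF, −78 °C
Reagents that add atoms: none
Why: SmI2 reduction of an α-alkoxy ketone, in which the ketyl expels the C2 oxygen (its C–O bond overlaps well with the carbonyl π system), a second electron gives the samarium enolate and MeOH protonates it, so that C2 becomes CH2 while the C5–O bond, its configuration, the sulfide and the acetate are untouched.

Step 9
Reactants: 11 4β-Ox-5β-hydroxy-6β-phenylthiocycloheptan-1-one
Product: 13 (4S,5R)-4-hydroxy-5-Ox-cyclohept-2-en-1-one (C5 OH and C4 Ox cis), via β-keto sulfone 12 (not isolated)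
Conditions: mCPBA (2.2 equiv), CH2Cl2, 0 °C; then Et3N (3 equiv), 0 °C to rt
Reagents that add atoms: none
Why: Sulfide-to-sulfone oxidation followed by E1cB loss of benzenesulfinate from the β-sulfonyl ketone regenerates the enone only towards the acidic C7 hydrogens, and doing this before silylation drains any transannular hemiketal form of 11 into the open enone.

Step 10
Reactants: 13 (4S,5R)-4-hydroxy-5-Ox-cyclohept-2-en-1-one
Product: 14 (4S,5R)-4-(tert-butyldimethylsilyloxy)-5-Ox-cyclohept-2-en-1-one
Conditions: TBSOTf, 2,6-lutidine, CH2Cl2, −78 to 0 °C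
Reagents that add atoms: tert-butyldimethylsilyl triflate, CC(C)(C)[Si](C)(C)OS(=O)(=O)C(F)(F)F
Why: Silylation of a hindered secondary allylic alcohol with a silyl triflate and a non-nucleophilic base leaves C5 unchanged and provides the bulky β-face group that directs the next step.

Step 11
Reactants: 14 (4S,5R)-4-(tert-butyldimethylsilyloxy)-5-Ox-cyclohept-2-en-1-one; 15 isopropenylmagnesium bromide
Product: 16 trimethylsilyl enol ether (C1=C7) of 4β-Ox-5β-silyloxy-6α-isopropenylcycloheptanone
Conditions: CuBr·SMe2 (0.1 equiv), TMSCl, HMPA, THF, −78 °C, 15 added dropwise; Et3N, cold aq NaHCO3 work-up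
Reagents that add atoms: chlorotrimethylsilane, C[Si](C)(C)Cl
Why: Copper-catalysed, chlorosilane-accelerated conjugate addition of a Grignard reagent, in which the organocopper species attacks C6 from the α face anti to the C5 silyloxy and C4 Ox groups, the enolate is trapped regiospecifically on oxygen, and the low temperature and fast 1,4-pathway spare the tertiary acetate.

Step 12
Reactants: 16 trimethylsilyl enol ether; 17 allyl iodide
Product: 19 (2R,3S,4S,5R)-2-allyl-3-isopropenyl-4-(tert-butyldimethylsilyloxy)-5-Ox-cycloheptan-1-one (C7 allyl β and C6 isopropenyl α), via benzyltrimethylammonium enolate 18 (not isolated)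
Conditions: anhydrous BnMe3NF (1.1 equiv), 17 (3 equiv), 4 Å molecular sieves, THF, −20 °C to rt
Reagents that add atoms: none
Why: Fluoride-induced desilylation releases the C1/C7 quaternary ammonium enolate regiospecifically without any organolithium that would attack the acetate, and its SN2 alkylation by allyl iodide occurs anti to the C6 isopropenyl group to give the trans-2,3 relationship, which is also the thermodynamically preferred one.

Step 13
Reactants: 19 2-allyl-3-isopropenyl cycloheptanone
Product: 20 trans-fused hydroazulenone (C1 ketone, C9=C10 with methyl on C10, H6 β and H7 α, 5β-silyloxy, 4β-Ox)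
Conditions: second-generation Grubbs catalyst (H2IMes)(PCy3)Cl2Ru=CHPh (5 mol %), CH2Cl2 (high dilution), 40 °C
Reagents that add atoms: none
Why: Ring-closing metathesis initiates at the monosubstituted allyl alkene and closes onto the 1,1-disubstituted isopropenyl group to give the trisubstituted cyclopentene, the gauche trans-vicinal arrangement allows the five-membered ring to form, and no stereocentre is touched.

Step 14
Reactants: 20 trans-fused hydroazulenone
Product: 21 C5 tert-butyldimethylsilyl ether of the target
Conditions: Zn, CH2Br2, TiCl4 (reagent pre-formed in THF, −40 to 5 °C), CH2Cl2, 0 °C to rt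
Reagents that add atoms: dibromomethane, BrCBr
Why: Takai–Lombardo methylenation uses a non-basic gem-dimetallic reagent that converts ketones but not esters, so the epimerisable C7 centre next to the carbonyl, the acetate and the silyl ether should survive.

Step 15
Reactants: 21 C5 silyl ether of the target
Product: 22 target CNP0302132.3, 2-[(2S,5R)-5-[(3aS,4S,5R,8aR)-4-hydroxy-3-methyl-8-methylidene-1,3a,4,5,6,7,8,8a-octahydroazulen-5-yl]-5-methyloxolan-2-yl]propan-2-yl acetate
Conditions: HF·pyridine, pyridine, THF, 0 °C to rt
Reagents that add atoms: none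
Why: Fluoride-mediated desilylation in a pyridine-buffered medium cleaves the Si–O bond only, so the tertiary acetate, the exocyclic methylene and all six stereocentres remain as set.

Compound list
1 | (R)-(−)-linalool | C=C[C@](C)(O)CCC=C(C)C | starting material
2 | (3R,6R)-6,7-epoxylinalool | C=C[C@](C)(O)CC[C@H]1OC1(C)C | intermediate
3 | (2S,5R)-cis-furanoid linalool oxide | C=C[C@@]1(C)CC[C@@H](C(C)(C)O)O1 | intermediate
4 | cis-linalool oxide acetate | C=C[C@@]1(C)CC[C@@H](C(C)(C)OC(C)=O)O1 | intermediate
5 | furfuryl alcohol | OCc1ccco1 | starting material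
6 | 6-hydroxy-2H-pyran-3(6H)-one (racemic) | OC1C=CC(=O)CO1 | intermediate
7 | 6-acetoxy-2H-pyran-3(6H)-one (racemic) | CC(=O)OC1C=CC(=O)CO1 | intermediate
8 | 3-oxidopyrylium ylide (not isolated) | [O-]c1ccc[o+]c1 | intermediate
9 | (1S,5S,6R)-6-exo-Ox-8-oxabicyclo[3.2.1]oct-3-en-2-one | O=C1[C@@H]2C[C@@H]([C@@]3(C)CC[C@@H](C(C)(C)OC(C)=O)O3)[C@@H](O2)C=C1 | intermediate
10 | 4-exo-phenylthio-6-exo-Ox-8-oxabicyclo[3.2.1]octan-2-one | O=C1[C@@H]2C[C@@H]([C@@]3(C)CC[C@@H](C(C)(C)OC(C)=O)O3)[C@@H](O2)[C@@H](Sc4ccccc4)C1 | intermediate
11 | 4β-Ox-5β-hydroxy-6β-phenylthiocycloheptan-1-one | O=C1CC[C@@H]([C@@]2(C)CC[C@@H](C(C)(C)OC(C)=O)O2)[C@@H](O)[C@@H](Sc3ccccc3)C1 | intermediate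
12 | 4β-Ox-5β-hydroxy-6β-phenylsulfonylcycloheptan-1-one (not isolated) | O=C1CC[C@@H]([C@@]2(C)CC[C@@H](C(C)(C)OC(C)=O)O2)[C@@H](O)[C@@H](S(=O)(=O)c3ccccc3)C1 | intermediate
13 | (4S,5R)-4-hydroxy-5-Ox-cyclohept-2-en-1-one | O=C1CC[C@@H]([C@@]2(C)CC[C@@H](C(C)(C)OC(C)=O)O2)[C@@H](O)C=C1 | intermediate
14 | (4S,5R)-4-(tert-butyldimethylsilyloxy)-5-Ox-cyclohept-2-en-1-one | O=C1CC[C@@H]([C@@]2(C)CC[C@@H](C(C)(C)OC(C)=O)O2)[C@@H](O[Si](C)(C)C(C)(C)C)C=C1 | intermediate
15 | isopropenylmagnesium bromide | C=C(C)[Mg]Br | starting material
16 | trimethylsilyl enol ether (C1=C7), 6α-isopropenyl, 5β-silyloxy, 4β-Ox | C[Si](C)(C)OC1=C[C@@H](C(C)=C)[C@H](O[Si](C)(C)C(C)(C)C)[C@H]([C@@]2(C)CC[C@@H](C(C)(C)OC(C)=O)O2)CC1 | intermediate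
17 | allyl iodide | C=CCI | starting material
18 | benzyltrimethylammonium C1/C7 enolate (not isolated) | [O-]C1=C[C@@H](C(C)=C)[C@H](O[Si](C)(C)C(C)(C)C)[C@H]([C@@]2(C)CC[C@@H](C(C)(C)OC(C)=O)O2)CC1.C[N+](C)(C)Cc1ccccc1 | intermediate
19 | (2R,3S,4S,5R)-2-allyl-3-isopropenyl-4-(tert-butyldimethylsilyloxy)-5-Ox-cycloheptan-1-one | O=C1CC[C@@H]([C@@]2(C)CC[C@@H](C(C)(C)OC(C)=O)O2)[C@@H](O[Si](C)(C)C(C)(C)C)[C@H](C(C)=C)[C@H]1CC=C | intermediate
20 | trans-fused hydroazulenone | O=C1CC[C@@H]([C@@]2(C)CC[C@@H](C(C)(C)OC(C)=O)O2)[C@@H](O[Si](C)(C)C(C)(C)C)[C@@H]2C(C)=CC[C@@H]12 | intermediate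
21 | C5 tert-butyldimethylsilyl ether of the target | C=C1CC[C@@H]([C@@]2(C)CC[C@@H](C(C)(C)OC(C)=O)O2)[C@@H](O[Si](C)(C)C(C)(C)C)[C@@H]2C(C)=CC[C@@H]12 | intermediate
22 | CNP0302132.3 | C=C1CC[C@@H]([C@@]2(C)CC[C@@H](C(C)(C)OC(C)=O)O2)[C@@H](O)[C@@H]2C(C)=CC[C@@H]12 | target

Total step count: 15. Longest linear sequence: 13 (steps 1–3 and 6–15).

Steps most likely to fail

**Step 6.**
- Risk: dimerisation and base-induced decay of the ylide may outrun its addition to an unactivated vinyl group on a quaternary carbon. The two faces of that vinyl group may also be discriminated poorly.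
- Fallback, from 4 back to 14: the cycloaddition is abandoned and the ring is assembled stepwise around the same vinyl carbons. The inner carbon stays C4, the terminal one becomes C5, and the ring is closed at C6=C7 by metathesis.
- Hydroboration–oxidation of 4 (9-BBN, then NaBO3) gives 2-Ox-ethanol F1, and Dess–Martin oxidation gives 2-Ox-acetaldehyde F2.
- Enamine-catalysed Michael addition of F2 to methyl vinyl ketone with (S)-diphenylprolinol trimethylsilyl ether forms C3–C4 and sets C4 under catalyst control, giving 2-Ox-5-oxohexanal F3.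
- Aldehyde-selective Nozaki–Hiyama–Kishi vinylation (vinyl bromide, CrCl2, catalytic NiCl2, DMF) leaves the methyl ketone and the acetate alone. By Felkin–Anh approach anti to the bulky Ox group it should give the C4/C5 relationship of 13 in 6-hydroxy-5-Ox-oct-7-en-2-one F4.
- F4 is silylated (TBSOTf, 2,6-lutidine) to 6-(tert-butyldimethylsilyloxy)-5-Ox-oct-7-en-2-one F5.
- Kinetic enolisation of the methyl ketone (LDA, −78 °C) and reaction with dimethyl(methylidene)ammonium iodide (Eschenmoser's salt) give the Mannich base 1-(dimethylamino)-7-(tert-butyldimethylsilyloxy)-6-Ox-non-8-en-3-one F6.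
- Quaternisation with MeI and mild base then give 7-(tert-butyldimethylsilyloxy)-6-Ox-nona-1,8-dien-3-one F7.
- Ring-closing metathesis of F7 with the second-generation Grubbs catalyst delivers 14.

**Step 12.**
- Risk: proton transfer between the product ketone and the naked enolate may scramble the enolate position and cause over-allylation.
- Risk: traces of water in the fluoride source may simply protonate the enolate, and fluoride may begin to strip the C5 silyl ether.
- Fallback, from 14 back to 19: the SN2 alkylation is replaced by π-allylpalladium chemistry. The cuprate made from 15 and CuBr·SMe2 is added to 14 and the enolate is quenched on oxygen with allyl chloroformate to give the allyl enol carbonate F8.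
- Catalytic Pd(PPh3)4 in THF at rt then triggers the decarboxylative Tsuji allylation. This forms C7–C8 regiospecifically under neutral conditions and anti to the isopropenyl group.

**Step 14.**
- Risk: the ketone next to the ring fusion may be methylenated slowly.
- Risk: prolonged exposure to the Lewis-acidic titanium and zinc salts may epimerise C7 towards the cis-fused isomer or ionise the tertiary acetate.
- Fallback, from 19 back to 21: the order of events is inverted. The less encumbered monocyclic ketone 19, in which the trans C6/C7 arrangement is also the equilibrium one, is methylenated first to the triene 1-methylidene-2-allyl-3-isopropenyl-4-(tert-butyldimethylsilyloxy)-5-Ox-cycloheptane F9.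
- Ring-closing metathesis follows. Only the allyl/isopropenyl pair can form an unstrained ring, since either partner combined with the exocyclic methylene would give a cyclobutene, so 21 should result.

Further compounds
F1 | step 6 | 2-Ox-ethanol | OCC[C@@]1(C)CC[C@@H](C(C)(C)OC(C)=O)O1
F2 | step 6 | 2-Ox-acetaldehyde | O=CC[C@@]1(C)CC[C@@H](C(C)(C)OC(C)=O)O1
F3 | step 6 | 2-Ox-5-oxohexanal | CC(=O)CC[C@@H]([C@@]1(C)CC[C@@H](C(C)(C)OC(C)=O)O1)C=O
F4 | step 6 | 6-hydroxy-5-Ox-oct-7-en-2-one | CC(=O)CC[C@@H]([C@@]1(C)CC[C@@H](C(C)(C)OC(C)=O)O1)[C@@H](O)C=C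
F5 | step 6 | 6-(tert-butyldimethylsilyloxy)-5-Ox-oct-7-en-2-one | CC(=O)CC[C@@H]([C@@]1(C)CC[C@@H](C(C)(C)OC(C)=O)O1)[C@@H](O[Si](C)(C)C(C)(C)C)C=C
F6 | step 6 | 1-(dimethylamino)-7-(tert-butyldimethylsilyloxy)-6-Ox-non-8-en-3-one | CN(C)CCC(=O)CC[C@@H]([C@@]1(C)CC[C@@H](C(C)(C)OC(C)=O)O1)[C@@H](O[Si](C)(C)C(C)(C)C)C=C
F7 | step 6 | 7-(tert-butyldimethylsilyloxy)-6-Ox-nona-1,8-dien-3-one | C=CC(=O)CC[C@@H]([C@@]1(C)CC[C@@H](C(C)(C)OC(C)=O)O1)[C@@H](O[Si](C)(C)C(C)(C)C)C=C
F8 | step 12 | allyl enol carbonate (C1=C7) of 4β-Ox-5β-silyloxy-6α-isopropenylcycloheptanone | C=CCOC(=O)OC1=C[C@@H](C(C)=C)[C@H](O[Si](C)(C)C(C)(C)C)[C@H]([C@@]2(C)CC[C@@H](C(C)(C)OC(C)=O)O2)CC1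
F9 | step 14 | 1-methylidene-2-allyl-3-isopropenyl-4-(tert-butyldimethylsilyloxy)-5-Ox-cycloheptane | C=C1CC[C@@H]([C@@]2(C)CC[C@@H](C(C)(C)OC(C)=O)O2)[C@@H](O[Si](C)(C)C(C)(C)C)[C@H](C(C)=C)[C@H]1CC=C
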